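**Retrosynthetic overview**
- Target 20 comes from 5,7,8,3',4'-pentamethoxyflavone 14 by O-demethylation, peracetylation, selective removal of the 7-acetate, sulfation at O7 and removal of the other acetates.
- The strategy rests on one feature: the C4 carbonyl lies between C4a of ring A and the C3=C2–aryl unit, and O1 sits on C8a, ortho to C4a. Ring C is therefore assembled from ortho-iodophenol 9 (C4a–I, C8a–OH), carbon monoxide 11 (C4) and arylacetylene 10 (C3, C2, ring B).
- Iodophenol 9 comes from 2-hydroxy-4,6-dimethoxybenzaldehyde 1 by carbamoylation, Baeyer–Villiger oxidation, methylation, carbamate-directed ortho-iodination and carbamate hydrolysis.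
- Ring order: rings A and B are bought; ring C is the only ring formed (step 6).

Key step: step 6

Assumption: the target is drawn as the free hydrogen sulfate, so the last step ends with a cold cation exchange. Aryl hydrogen sulfates hydrolyse under their own acidity, so 20 should be kept cold and dry. Flavone numbering (O1, C2 to C8a, primed positions on ring B) is used from compound 12 onward.

Step 1
Reactants: 1 2-hydroxy-4,6-dimethoxybenzaldehyde; 2 N,N-diethylcarbamoyl chloride
Product: 3 2-formyl-3,5-dimethoxyphenyl N,N-diethylcarbamate
Conditions: K2CO3, MeCN, reflux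
Reagents that add atoms: none
Why: O-carbamoylation of the phenoxide should be clean because the chelated ortho-hydroxyl, once deprotonated by K2CO3, is the only nucleophile in 1.

Step 2
Reactants: 3 2-formyl-3,5-dimethoxyphenyl N,N-diethylcarbamate
Product: 5 2-hydroxy-3,5-dimethoxyphenyl N,N-diethylcarbamate, via aryl formate 4 (not isolated)
Conditions: mCPBA, CH2Cl2, 0 °C to rt; then MeOH, HCl (5 mol %), rt
Reagents that add atoms: mCPBA, O=C(OO)c1cccc(Cl)c1
Why: In this Baeyer–Villiger (Dakin-type) oxidation the electron-rich aryl group with ortho- and para-oxygen donors should migrate in preference to hydride, and acid-catalysed methanolysis of the formate frees the phenol without forming a phenoxide next to the carbamate, so no O-to-O carbamoyl transfer is expected.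

Step 3
Reactants: 5 2-hydroxy-3,5-dimethoxyphenyl N,N-diethylcarbamate
Product: 6 2,3,5-trimethoxyphenyl N,N-diethylcarbamate
Conditions: MeI (excess), K2CO3, acetone, rt
Reagents that add atoms: iodomethane, CI
Why: In this Williamson methylation, excess iodomethane at room temperature should trap the phenoxide faster than it can attack the weakly electrophilic neighbouring diethylcarbamate.

Step 4
Reactants: 6 2,3,5-trimethoxyphenyl N,N-diethylcarbamate
Product: 8 2-iodo-3,5,6-trimethoxyphenyl N,N-diethylcarbamate, via aryllithium 7 (not isolated)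
Conditions: s-BuLi, TMEDA, THF, −78 °C; then I2, THF, −78 °C to rt
Reagents that add atoms: iodine, II
Why: In this directed ortho-metalation the O-carbamate is the strongest director, so its only free ortho position (C6, also flanked by the C5 methoxy) should be lithiated in preference to C4 between two methoxy groups, and at −78 °C the aryllithium is iodinated before an anionic ortho-Fries shift can set in.

Step 5
Reactants: 8 2-iodo-3,5,6-trimethoxyphenyl N,N-diethylcarbamate
Product: 9 2-iodo-3,5,6-trimethoxyphenol
Conditions: NaOH, EtOH/H2O, reflux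
Reagents that add atoms: none
Why: Base hydrolysis of the aryl carbamate (hydroxide adds to the carbamate carbonyl and the aryloxide leaves) should free the phenol, while the electron-rich aryl iodide is inert to hydroxide.

Step 6
Reactants: 9 2-iodo-3,5,6-trimethoxyphenol; 10 4-ethynyl-1,2-dimethoxybenzene; 11 carbon monoxide
Product: 14 5,7,8,3',4'-pentamethoxyflavone, via ynone 12 (not isolated), via enaminone 13 (not isolated)
Conditions: PdCl2(PPh3)2 (5 mol %), CO (20 bar), Et2NH, 120 °C, autoclave
Reagents that add atoms: none
Why: PdCl2(PPh3)2 is reduced in the amine to zerovalent palladium, which inserts into the C–I bond of 9 at the future C4a; carbon monoxide then inserts to give an aroyl complex of divalent palladium, and the acetylide formed from 10 and diethylamine is coupled by reductive elimination to give ynone 12 (bonds C4a–C4 and C4–C3). Diethylamine adds to 12 to give enaminone 13, whose β-carbon (the future C2) is attacked by the ortho-hydroxyl with loss of the amine, forming O1–C2 and closing ring C by a 6-endo-trig addition–elimination. The closest known reaction type is the carbonylative Sonogashira annulation of ortho-iodophenols with terminal alkynes to chromones and flavones. No stereocentre is formed. The step needs carbonylation before alkynylation, which CO pressure and the electron-rich, doubly ortho-substituted aryl–palladium species (fast CO uptake, slow direct coupling) should secure, and it needs six-membered instead of five-membered (aurone) closure, which the enaminone secures because only its β-carbon is electrophilic. Because C4a and C8a are defined by the iodine and the hydroxyl of 9, the 5,7,8-oxygenation of ring A cannot be scrambled.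

Step 7
Reactants: 14 5,7,8,3',4'-pentamethoxyflavone
Product: 15 5,7,8,3',4'-pentahydroxyflavone (8-hydroxyluteolin)
Conditions: BBr3 (12 equiv), CH2Cl2, −78 °C to rt, Ar; then MeOH/H2O, 0 °C
Reagents that add atoms: none
Why: In this Lewis-acid cleavage of aryl methyl ethers, bromide attacks the methyl group of each boron-complexed ether, and working water-free at or below room temperature with a cold quench should keep the pyrone ring closed, so acid-induced Wessely–Moser isomerisation to the 5,6,7-pattern is not expected.

Step 8
Reactants: 15 5,7,8,3',4'-pentahydroxyflavone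
Product: 16 5,7,8,3',4'-penta-O-acetyl-8-hydroxyluteolin
Conditions: Ac2O, pyridine, DMAP (5 mol %), rt, Ar
Reagents that add atoms: acetic anhydride, CC(=O)OC(C)=O
Why: Acyl transfer with nucleophilic catalysis by DMAP should acetylate all five phenols, including the hydrogen-bonded 5-hydroxyl.

Step 9
Reactants: 16 5,7,8,3',4'-penta-O-acetyl-8-hydroxyluteolin
Product: 17 5,8,3',4'-tetra-O-acetyl-8-hydroxyluteolin (7-hydroxyl free)
Conditions: PhSH (1.2 equiv), imidazole (0.3 equiv), NMP, 0 °C
Reagents that add atoms: none
Why: In this chemoselective thiolysis the thiolate attacks the acetate whose phenoxide is the best leaving group, which is the one on O7 (para to the C4 carbonyl through C4a), and the same acidity order should keep the neighbouring acetyl group on O8 instead of letting it migrate to O7.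

Step 10
Reactants: 17 5,8,3',4'-tetra-O-acetyl-8-hydroxyluteolin
Product: 18 pyridinium 5,8,3',4'-tetra-O-acetyl-8-hydroxyluteolin 7-sulfate
Conditions: SO3·pyridine (5 equiv), pyridine, rt
Reagents that add atoms: sulfur trioxide–pyridine complex, [O-]S(=O)(=O)[n+]1ccccc1
Why: In this O-sulfation of a phenol by an amine–sulfur trioxide complex only the 7-hydroxyl is free, and the product is held as its pyridinium salt.

Step 11
Reactants: 18 pyridinium 5,8,3',4'-tetra-O-acetyl-8-hydroxyluteolin 7-sulfate
Product: 20 8-hydroxyluteolin 7-(hydrogen sulfate), via ammonium salt 19 (not isolated)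
Conditions: NH3 (7 M in MeOH), 0 °C to rt, Ar; then Dowex 50WX8 (H+ form), H2O/MeOH, 0 °C, freeze-dry
Reagents that add atoms: none
Why: Ammonolysis of the four aryl acetates is fast while the aryl sulfate monoester anion is inert to nucleophiles, and a brief cold exchange of ammonium for a proton on the sulfonic acid resin should give the hydrogen sulfate.

**Compound list**
1 | 2-hydroxy-4,6-dimethoxybenzaldehyde | COc1cc(O)c(C=O)c(OC)c1 | starting material
2 | N,N-diethylcarbamoyl chloride | CCN(CC)C(Cl)=O | starting material
3 | 2-formyl-3,5-dimethoxyphenyl N,N-diethylcarbamate | CCN(CC)C(=O)Oc1cc(OC)cc(OC)c1C=O | intermediate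
4 | 2-(formyloxy)-3,5-dimethoxyphenyl N,N-diethylcarbamate (aryl formate, not isolated) | CCN(CC)C(=O)Oc1cc(OC)cc(OC)c1OC=O | intermediate
5 | 2-hydroxy-3,5-dimethoxyphenyl N,N-diethylcarbamate | CCN(CC)C(=O)Oc1cc(OC)cc(OC)c1O | intermediate
6 | 2,3,5-trimethoxyphenyl N,N-diethylcarbamate | CCN(CC)C(=O)Oc1cc(OC)cc(OC)c1OC | intermediate
7 | 2-lithio-3,5,6-trimethoxyphenyl N,N-diethylcarbamate (aryllithium, not isolated) | CCN(CC)C(=O)Oc1c([Li])c(OC)cc(OC)c1OC | intermediate
8 | 2-iodo-3,5,6-trimethoxyphenyl N,N-diethylcarbamate | CCN(CC)C(=O)Oc1c(I)c(OC)cc(OC)c1OC | intermediate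
9 | 2-iodo-3,5,6-trimethoxyphenol | COc1cc(OC)c(OC)c(O)c1I | intermediate
10 | 4-ethynyl-1,2-dimethoxybenzene | C#Cc1ccc(OC)c(OC)c1 | starting material
11 | carbon monoxide | [C-]#[O+] | starting material
12 | 3-(3,4-dimethoxyphenyl)-1-(2-hydroxy-3,4,6-trimethoxyphenyl)prop-2-yn-1-one (ynone, not isolated) | COc1ccc(C#CC(=O)c2c(OC)cc(OC)c(OC)c2O)cc1OC | intermediate
13 | (E)-3-(diethylamino)-3-(3,4-dimethoxyphenyl)-1-(2-hydroxy-3,4,6-trimethoxyphenyl)prop-2-en-1-one (enaminone, not isolated; either alkene geometry would close) | CCN(CC)/C(=C/C(=O)c1c(OC)cc(OC)c(OC)c1O)c1ccc(OC)c(OC)c1 | intermediate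
14 | 2-(3,4-dimethoxyphenyl)-5,7,8-trimethoxy-4H-chromen-4-one (5,7,8,3',4'-pentamethoxyflavone) | COc1ccc(-c2cc(=O)c3c(OC)cc(OC)c(OC)c3o2)cc1OC | intermediate
15 | 2-(3,4-dihydroxyphenyl)-5,7,8-trihydroxy-4H-chromen-4-one (8-hydroxyluteolin) | O=c1cc(-c2ccc(O)c(O)c2)oc2c(O)c(O)cc(O)c12 | intermediate
16 | 5,7,8,3',4'-penta-O-acetyl-8-hydroxyluteolin | CC(=O)Oc1ccc(-c2cc(=O)c3c(OC(C)=O)cc(OC(C)=O)c(OC(C)=O)c3o2)cc1OC(C)=O | intermediate
17 | 5,8,3',4'-tetra-O-acetyl-8-hydroxyluteolin (7-hydroxyl free) | CC(=O)Oc1ccc(-c2cc(=O)c3c(OC(C)=O)cc(O)c(OC(C)=O)c3o2)cc1OC(C)=O | intermediate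
18 | pyridinium 5,8,3',4'-tetra-O-acetyl-8-hydroxyluteolin 7-sulfate | CC(=O)Oc1ccc(-c2cc(=O)c3c(OC(C)=O)cc(OS(=O)(=O)[O-])c(OC(C)=O)c3o2)cc1OC(C)=O.c1cc[nH+]cc1 | intermediate
19 | ammonium 8-hydroxyluteolin 7-sulfate (not isolated) | [NH4+].O=c1cc(-c2ccc(O)c(O)c2)oc2c(O)c(OS(=O)(=O)[O-])cc(O)c12 | intermediate
20 | 8-hydroxyluteolin 7-(hydrogen sulfate) | O=c1cc(-c2ccc(O)c(O)c2)oc2c(O)c(OS(=O)(=O)O)cc(O)c12 | target

**Totals**
Total step count: 11. Longest linear sequence: 11 steps (1 to 20); alkyne 10 and carbon monoxide 11 are bought.

**Steps most likely to fail**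

Step 6. The electron-rich, doubly ortho-substituted aryl iodide may add slowly to zerovalent palladium. Direct alkynylation without CO uptake, followed by closure to a 2-arylbenzofuran, or five-membered closure to the aurone, may also compete. The fallback sets out from 9 and forms the C4a–C4 bond with an arylmagnesium reagent instead of palladium and carbon monoxide.
- Phenol 9 would be protected with MOMCl and iPr2NEt in CH2Cl2 as 2-iodo-1,4,5-trimethoxy-3-(methoxymethoxy)benzene F1.
- Alkyne 10 would be deprotonated with n-BuLi and acylated with N-methoxy-N-methylcarbamoyl chloride to give 3-(3,4-dimethoxyphenyl)-N-methoxy-N-methylprop-2-ynamide F2.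
- Iodine–magnesium exchange on F1 (iPrMgCl·LiCl, THF, −20 °C) and acylation with F2 should give 3-(3,4-dimethoxyphenyl)-1-[2-(methoxymethoxy)-3,4,6-trimethoxyphenyl]prop-2-yn-1-one F3.
- HCl in MeOH would remove the acetal and give ynone 12, where the route is rejoined; diethylamine in ethanol at reflux would then close 12 through 13 to 14, as in the second half of step 6.

Step 9. Thiolysis may not stop at one acetate, may also attack the 4'- or 8-acetate, or the 8-acetyl group may shift to O7, so that a mixture of partly acetylated flavones results. The fallback sets out from 15 and goes to 20 without acetyl groups.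
- Sulfation with tetrabutylammonium hydrogen sulfate and N,N'-dicyclohexylcarbodiimide in pyridine at 4 °C is known to esterify the 7-hydroxyl of flavones first, because it is the most acidic.
- After size-exclusion chromatography this should give tetrabutylammonium 8-hydroxyluteolin 7-sulfate F4.
- The same cold cation exchange as in step 11 would then give 20.

Step 5. Hydrolysis of the doubly ortho-substituted diethylcarbamate may be slow, and the forcing conditions then needed may cost the iodine or a methyl ether. The fallback sets out from 8 and returns at 9.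
- Reductive cleavage with Cp2Zr(H)Cl (zirconocene chloride hydride) in THF at room temperature is a hydrozirconation of the carbamate carbonyl that collapses to the aryloxide and a formamide.
- It is known to tolerate aryl halides, and it makes no compound outside the list (F0).

**Further compounds**
F1 | step 6 | 2-iodo-1,4,5-trimethoxy-3-(methoxymethoxy)benzene | COCOc1c(I)c(OC)cc(OC)c1OC
F2 | step 6 | 3-(3,4-dimethoxyphenyl)-N-methoxy-N-methylprop-2-ynamide | CON(C)C(=O)C#Cc1ccc(OC)c(OC)c1
F3 | step 6 | 3-(3,4-dimethoxyphenyl)-1-[2-(methoxymethoxy)-3,4,6-trimethoxyphenyl]prop-2-yn-1-one | COCOc1c(C(=O)C#Cc2ccc(OC)c(OC)c2)c(OC)cc(OC)c1OC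
F4 | step 9 | tetrabutylammonium 8-hydroxyluteolin 7-sulfate | CCCC[N+](CCCC)(CCCC)CCCC.O=c1cc(-c2ccc(O)c(O)c2)oc2c(O)c(OS(=O)(=O)[O-])cc(O)c12
F0 | step 5 | none | none
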